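The earlier runs and the new flask stem from a simulated flask on assumed constants; the scatter is artificial.

How far does the rate of making left-handed product in the flask follow the catalyst charge at 30% conversion?

all flasks: gas 100 mM (held)

| flask | left-handed substrate | right-handed substrate | catalyst | remark |
|---|---|---|---|---|
| epsilon | 0.25 M | 0.25 M | 0.29 mM | run made earlier |
| delta | 0.25 M | 0.25 M | 0.65 mM | run made earlier |
| eta | 0.38 M | 0.38 M | 0.43 mM | run made earlier |
| flask | 0.25 M | 0.25 M | 0.43 mM |  |

- epsilon (time / min: left-handed product / %): 2.00: 4.4; 5.00: 9.1; 10.0: 19.0; 25.0: 32.8
- delta (time / min: left-handed product / %): 6.00: 20.8; 12.0: 35.4; 20.0: 44.4; 25.0: 44.2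
- eta (time / min: left-handed product / %): 2.00: 5.5; 5.00: 14.7; 10.0: 24.2; 25.0: 40.2

(scatter of a reading: 1 percentage point)

1. apparent order in catalyst when 30% of the left-handed substrate and right-handed substrate together are converted (percent change of the rate of making left-handed product for one percent more catalyst charged)

- catalyst is single-handed; left-handed substrate and right-handed substrate are mirror images of each other, charged as a racemate, each of them at the stated concentration
- at the start none of the gas is in solution

We climb the time scales, starting below the first reading. Whatever the gas and catalyst do early does not show clearly in epsilon, whose first-order constant is 0.0461 min⁻¹ at 2.00 min and 0.0427 min⁻¹ at 25.0 min. So we freeze gas and catalyst and let the left-handed substrate fall pseudo-first-order.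

The next rung is that fall. Scaled to the flask's catalyst, epsilon's reading at 25.0 min gives 0.0633 min⁻¹ and delta's at 12.0 min gives 0.0679 min⁻¹. Their mean is our catalyst-scaled constant, 0.0656 min⁻¹, which gives the left-handed substrate a life of 15.2 min, longer than the first-reading time.

On the top rung, delta reads 44.4% and 44.2%, each with a scatter of 1 percentage point, so this pair shows no plateau, and both readings stand below the left-handed half of the charge. For one substrate charge, we take a set conversion to mean the same left-handed substrate, so in our reckoning the order in catalyst is that of the constant. Our pair reads 1.09, from one reading per run, each with a scatter of 1 point, and we commit to about first order.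

The forecast gives 0.97, lower than our pair, and on substrate it says: "First order in substrate therefore holds".

The flask gives 1.0, so doubling the catalyst charge near this conversion doubles the rate of making left-handed product.

    reagent + catalyst + left-handed substrate → catalyst + left-handed product (k = 2600 L² mol⁻² min⁻¹)
    reagent + catalyst + right-handed substrate → catalyst + right-handed product (k = 1000 L² mol⁻² min⁻¹)
    catalyst ⇌ dormant form (K = 0.600, k = 0.0880 min⁻¹)
    gas ⇌ reagent, rate k4*(csat - [reagent]) (kL = 1.70 min⁻¹)

The dormant form holds a nearly steady share of the catalyst, 35.5% at 12.5 min and 37.4% at 25.0 min. With 0.0656 min⁻¹, our constant puts left-handed product at 40.3% after 25.0 min. The flask holds 41.0% then, and eta, with the same catalyst and more substrate, read 40.2% at 25.0 min.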